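A millimole per litre of free catalyst is the unit I reckon in. The partner can go through catalyst intermediate A to left-handed product, or it can fall apart to decomposed reagent. I count the route through catalyst intermediate B with the rest of the partner.

| flask | left-handed substrate | right-handed substrate | partner | free catalyst | remark | time |
|---|---|---|---|---|---|---|
| Sunday's | 0.20 M | 0.20 M | 0.30 M (fed, over 3.0 d) | 5 mM | run made earlier; the fed solution adds 0.20 times the starting volume |  |
| Thursday's | 0.20 M | 0.20 M | 0.30 M (fed, over 3.0 d) | 7.5 mM | run made earlier; the fed solution adds 0.20 times the starting volume |  |
| flask | 0.20 M | 0.20 M | 0.300 M (fed, over 3.0 d) | 10 mM | the fed solution adds 0.20 times the starting volume | 15 d |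

| run | time / d | left-handed substrate / % | left-handed product / % | right-handed substrate / % |
|---|---|---|---|---|
| Sunday's | 1.67 | 48.1 | 2.2 | 50.4 |
| Sunday's | 3.00 | 46.7 | 3.4 | 50.2 |
| Sunday's | 5.00 | 46.0 | 3.1 | 50.1 |
| Sunday's | 6.00 | 46.4 | 3.3 | 49.5 |
| Sunday's | 8.00 | 46.1 | 4.2 | 49.8 |
| Sunday's | 10.0 | 46.4 | 3.8 | 49.9 |
| Thursday's | 0.625 | 48.5 | 0 | 49.8 |
| Thursday's | 1.67 | 47.3 | 2.2 | 49.8 |
| Thursday's | 3.00 | 45.7 | 4.2 | 49.8 |
| Thursday's | 5.00 | 43.7 | 6.3 | 50.2 |
| Thursday's | 6.00 | 43.4 | 4.5 | 49.2 |
| Thursday's | 10.0 | 43.7 | 5.5 | 49.7 |

(readings scatter by 0.5 percentage points)

- free catalyst is single-handed; left-handed substrate and right-handed substrate are mirror images of each other, charged as a racemate, each of them at the stated concentration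
- every charge counts on the volume at the start, and the solution that is fed holds the whole dose
- the earlier runs were read with a standard deviation of 0.5 percentage points
- steps thought possible: partner + catalyst intermediate B -> free catalyst + right-handed product; free catalyst + left-handed substrate <-> catalyst intermediate A; free catalyst + right-handed substrate <-> catalyst intermediate B; partner -> decomposed reagent; partner + catalyst intermediate A -> free catalyst + left-handed product
- the reaction counts as stopped when no species that holds the left-handed substrate and right-handed substrate together changes by six tenths of a point or more over the second half of the time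

- the state of affairs at 15 d: stopped, and by what, or still going (no working catalyst is left / the partner has run out first / all of the left-handed substrate has reacted / forward and back rates have come level / it is still moving)
- conversion of left-handed substrate and right-handed substrate together at 15 d
- amount of left-handed product at 15 d, in percent of the left-handed substrate and right-handed substrate together charged
- amount of right-handed substrate at 15 d, in percent of the left-handed substrate and right-handed substrate together charged

Two extreme flasks can be done in the head. If no partner decomposed, the 0.300 M charged would exceed the 0.20 M of left-handed substrate, and left-handed product could reach at most 50.0%. If decomposition took all the partner, there would be no product. The runs lie near the second extreme. From 5.00 d on, left-handed product reads 3.60% on average in Sunday's run and 5.43% in Thursday's, far under that ceiling.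

Each partner step holds one partner, so the level of partner cancels from their ratio. I call that ratio the capture odds: partner turned into left-handed product, over the rest. The product readings put 4.80% of the partner into product in Sunday's run and 7.24% in Thursday's, so the odds are 0.0504 and 0.0781. Their logarithms to base ten are −1.30 and −1.11, and against the logarithm of catalyst they rise with slope 1.08. With readings scattered by 0.5 percentage points, I take that slope as one. The capture odds per millimolar of catalyst are then 0.0102 mM⁻¹.

For the flask, the odds are 0.102, logarithm −0.991. The share is 9.30%, so I commit to 6.97% of left-handed product. Left-handed substrate reads flat in both runs from 5.00 d, well before 15 d, so I expect this flask to stand still by then too. The forecast says the partner has run out first, with conversion 9.2%, left-handed product 6.7%, below mine, and right-handed substrate 49.7%, holding that “only a small share, proportional to catalyst, makes product”. The flask gives the partner has run out first, with conversion 8.34%, left-handed product 6.95% and right-handed substrate 49.4%.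

    partner + catalyst intermediate B → free catalyst + right-handed product (k = 3.30 × 10⁻⁵ L mol⁻¹ s⁻¹)
    free catalyst + left-handed substrate ⇌ catalyst intermediate A (K = 4.50 L mol⁻¹, k = 0.00910 L mol⁻¹ s⁻¹)
    free catalyst + right-handed substrate ⇌ catalyst intermediate B (K = 1.70 L mol⁻¹, k = 0.0150 L mol⁻¹ s⁻¹)
    partner → decomposed reagent (k = 1.50 × 10⁻⁵ s⁻¹)
    partner + catalyst intermediate A → free catalyst + left-handed product (k = 4.90 × 10⁻⁴ L mol⁻¹ s⁻¹)

The partner is the flask's limiting reagent: at 15.0 d, 0% of it is left against 84% of the left-handed substrate. The flask's left-handed product means odds of 0.102, or 0.0102 mM⁻¹ with its catalyst divided out, against my 0.0102 mM⁻¹. The neighbouring flask takes 0.075 M of partner with the same catalyst. I keep its odds at 0.102 and its share at 9.30%, and the reckoning gives 1.74% of left-handed product. That neighbouring flask holds 0% of its partner at 15.0 d and shows 1.80% of left-handed product.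

(The readings stem from a simulated flask for an exercise; noise was put on by code.)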